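**Retrosynthetic overview**

1. The target is two (2S)-5-hydroxy-7-methoxyflavanone units joined by the diaryl ether C4'–O–C6''. The last operations are BCl3 cleavage of the peri 5''-O-methyl ether and methanolysis of a 4'''-acetate.
2. Ring C'' of the second unit is cut at C4''–C4a'' (Friedel–Crafts acylation) and at C2''–O1'' (Mitsunobu inversion of an (R)-3-aryl-3-hydroxypropanoate). Ring A'' comes from symmetric 2,6-dimethoxyhydroquinone, so its two ortho positions are the same.
3. Ring C of the first unit is cut at O1–C2: catalytic asymmetric oxa-Michael closure of a 2',6'-dihydroxy-4'-methoxychalcone.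
4. The strategy rests on ring A of the first unit. It is a 2-acylphloroglucinol monomethyl ether (C5–OH, C7–OMe, C8a–O1, acyl on C4a), the aromatised form of a cinnamoyl triketide. It is cut at C4a–C8a back to a 6-(cinnamoylmethyl)-4-methoxy-2-pyranone (Mg(OMe)2 ring opening, Claisen recyclisation).
5. The pyranone precursor comes from lithiated 4-methoxy-6-methyl-2-pyranone and a cinnamoyl Weinreb amide built on an SNAr diaryl ether aldehyde. Ring order: A'' and B are bought, then ring A (step 6), ring C (step 7), ring C'' (step 13).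

Key step: step 6

Remark: the sense of induction in step 10 is assigned from the usual catalyst models and is to be confirmed on the first run (if reversed, the (S,S)-ligand is used); in step 7 the pseudoenantiomer that gives (2S)-12 is meant, the sense again being confirmed on the first run; 4-acetoxybenzoyl chloride is taken as a catalogue compound.

**Route**

Step 1
Reactants: 1 2,6-dimethoxy-1,4-benzoquinone
Product: 2 2,6-dimethoxybenzene-1,4-diol
Conditions: Na2S2O4, EtOAc/H2O, rt, argon
Reagents that add atoms: none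
Why: Dithionite reduction of a quinone to its hydroquinone is fast in a two-phase system, and the air-sensitive product is carried on directly under argon.

Step 2
Reactants: 2 2,6-dimethoxybenzene-1,4-diol
Product: 3 4-(benzyloxy)-2,6-dimethoxyphenol
Conditions: BnBr (1.0 equiv), K2CO3 (1.1 equiv), acetone, rt, argon
Reagents that add atoms: benzyl bromide, BrCc1ccccc1
Why: Williamson etherification under weak-base control, in which the 4-hydroxyl (flanked by two hydrogens and acidified by two meta methoxy groups) should be alkylated in preference to the 1-hydroxyl buried between two methoxy groups.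

Step 3
Reactants: 3 4-(benzyloxy)-2,6-dimethoxyphenol; 4 4-fluorobenzaldehyde
Product: 5 4-[4-(benzyloxy)-2,6-dimethoxyphenoxy]benzaldehyde
Conditions: K2CO3, DMF, 120 °C, argon
Reagents that add atoms: none
Why: Nucleophilic aromatic substitution (SNAr), the para-formyl group activating the C–F bond towards the hindered but electron-rich phenoxide.

Step 4
Reactants: 5 4-[4-(benzyloxy)-2,6-dimethoxyphenoxy]benzaldehyde; 6 diethyl [2-(methoxy(methyl)amino)-2-oxoethyl]phosphonate
Product: 7 (E)-3-{4-[4-(benzyloxy)-2,6-dimethoxyphenoxy]phenyl}-N-methoxy-N-methylprop-2-enamide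
Conditions: NaH, THF, 0 °C → rt
Reagents that add atoms: none
Why: Horner–Wadsworth–Emmons olefination with a stabilised phosphonate anion should give the E-cinnamoyl Weinreb amide.

Step 5
Reactants: 7 (E)-cinnamoyl Weinreb amide; 8 4-methoxy-6-methyl-2H-pyran-2-one
Product: 9 6-[(E)-4-{4-[4-(benzyloxy)-2,6-dimethoxyphenoxy]phenyl}-2-oxobut-3-en-1-yl]-4-methoxy-2H-pyran-2-one
Conditions: 8 (1.5 equiv), LiN(SiMe3)2 (1.5 equiv), THF, −78 °C; then 7, −78 → −30 °C; aq NH4Cl
Reagents that add atoms: none
Why: Claisen-type acylation of the extended dienolate formed at the C6 methyl group, where the chelated tetrahedral adduct of the Weinreb amide prevents over-addition and proton quench, and carbonyl attack is preferred because an unsaturated amide is a poor Michael acceptor.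

Step 6
Reactants: 9 6-(cinnamoylmethyl)-4-methoxy-2-pyranone
Product: 11 (E)-3-{4-[4-(benzyloxy)-2,6-dimethoxyphenoxy]phenyl}-1-(2,6-dihydroxy-4-methoxyphenyl)prop-2-en-1-one, via ring-opened triketide methyl ester 10 (not isolated)
Conditions: Mg(OMe)2 (6 equiv), MeOH, reflux; cold 1 M HCl work-up
Reagents that add atoms: none
Why: Methoxide adds to the lactone carbonyl of 9 and opens the ring to the triketide ester 10, in which the enol ether double bond keeps the ester carbon and the C4 methylene on the same side; the magnesium-chelated 5,7-diketonate of 10 then attacks the ester carbon through C6, methoxide is expelled and the resulting cyclohexenedione enolises to the aromatic ring. The closest known reaction type is the magnesium methoxide recyclisation of 6-(2-oxoalkyl)-4-methoxy-2-pyranones to acylphloroglucinol monomethyl ethers, a laboratory counterpart of the chalcone synthase Claisen cyclisation. Ring A closes in the 6-exo-trig mode at the ester carbonyl, the new bond joining the acyl-bearing carbon (later C4a) to a hydroxyl-bearing carbon (later C8a; C5 and C8a are equivalent in the chalcone). No stereocentre is formed, and the E-enone is carried through unchanged. The step needs Claisen C-acylation to win over aldol closure onto the cinnamoyl ketone (which would give a stilbene-type resorcylate) and over conjugate addition to the enone: the C6 methylene between two ketones is by far the most acidic site and is held by magnesium as a C-nucleophilic chelate whose carbonyls are poor electrophiles, while C2 of the enol ether could react only through a much less favoured γ-deprotonated dienolate. The methoxy group of the pyranone ends up as the 4'-methoxy group without any selective methylation, and the chalcone should stay open as its magnesium bis-phenoxide until the cold acidic work-up.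

Step 7
Reactants: 11 2',6'-dihydroxy-4'-methoxychalcone
Product: 12 (2S)-2-{4-[4-(benzyloxy)-2,6-dimethoxyphenoxy]phenyl}-5-hydroxy-7-methoxychroman-4-one
Conditions: 9-epi-quinine- or 9-epi-quinidine-derived [3,5-bis(trifluoromethyl)phenyl]thiourea (10 mol %, pseudoenantiomer chosen for the 2S configuration), toluene, −20 °C; recrystallisation
Reagents that add atoms: none
Why: Catalytic asymmetric intramolecular oxa-Michael addition (6-endo-trig chalcone–flavanone isomerisation), in which the quinuclidine deprotonates the non-chelated hydroxyl (either one, as the two are equivalent) while the thiourea binds the enone carbonyl, so that the phenoxide should add to one face of the β-carbon and set C2 as S; low temperature and a non-polar solvent hold back the uncatalysed closure and the retro-Michael opening.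

Step 8
Reactants: 12 (2S)-benzyl-protected flavanone
Product: 13 (2S)-5-hydroxy-2-[4-(4-hydroxy-2,6-dimethoxyphenoxy)phenyl]-7-methoxychroman-4-one
Conditions: H2 (1 atm), Pd/C, EtOAc, rt
Reagents that add atoms: none
Why: Hydrogenolysis of the benzyl aryl ether under neutral conditions, which should leave the chelated ketone, the cyclic C2–O1 bond and the C2 stereocentre untouched when stopped at consumption of 12.

Step 9
Reactants: 14 4-acetoxybenzoyl chloride; 15 Meldrum's acid (2,2-dimethyl-1,3-dioxane-4,6-dione)
Product: 17 tert-butyl 3-(4-acetoxyphenyl)-3-oxopropanoate, via acyl Meldrum's acid 16 (not isolated)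
Conditions: pyridine, CH2Cl2, 0 °C → rt; then t-BuOH, toluene, 90 °C
Reagents that add atoms: tert-butanol, CC(C)(C)O
Why: C-acylation of Meldrum's acid followed by thermal alcoholysis through the acylketene gives the β-keto ester with loss of acetone and CO2 under neutral conditions that spare the aryl acetate.

Step 10
Reactants: 17 tert-butyl 3-(4-acetoxyphenyl)-3-oxopropanoate
Product: 18 tert-butyl (3R)-3-(4-acetoxyphenyl)-3-hydroxypropanoate
Conditions: RuCl(p-cymene)[(R,R)-TsDPEN] (1 mol %), HCO2H/Et3N (5:2), CH2Cl2, rt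
Reagents that add atoms: none
Why: Noyori–Ikariya asymmetric transfer hydrogenation, in which the ruthenium hydride of the (R,R)-ligand delivers hydride to the aryl ketone through the six-membered outer-sphere transition state with the aryl group held by a CH–π contact, which should set the carbinol as R.

Step 11
Reactants: 13 (2S)-flavanone phenol; 18 tert-butyl (3R)-3-(4-acetoxyphenyl)-3-hydroxypropanoate
Product: 19 tert-butyl (3S)-3-(4-acetoxyphenyl)-3-[4-{4-[(2S)-5-hydroxy-7-methoxy-4-oxochroman-2-yl]phenoxy}-3,5-dimethoxyphenoxy]propanoate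
Conditions: PPh3, DIAD, THF, 0 °C → rt
Reagents that add atoms: none
Why: Mitsunobu etherification, in which the unhindered ring A'' phenol displaces the oxyphosphonium of the benzylic alcohol by SN2 with inversion (R to S); the electron-poor 4-acetoxyphenyl group disfavours ionisation and the chelated 5-hydroxyl is too poor a nucleophile to compete.

Step 12
Reactants: 19 tert-butyl ester
Product: 20 (3S)-3-(4-acetoxyphenyl)-3-[4-{4-[(2S)-5-hydroxy-7-methoxy-4-oxochroman-2-yl]phenoxy}-3,5-dimethoxyphenoxy]propanoic acid
Conditions: TFA/CH2Cl2 (1:4), anisole, 0 °C → rt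
Reagents that add atoms: none
Why: Acidolysis of the tert-butyl ester (E1 loss of isobutene, anisole as cation scavenger) frees the acid without base, so the flavanone stereocentre and the aryl acetate should be untouched.

Step 13
Reactants: 20 carboxylic acid
Product: 22 4-[(2S)-6-{4-[(2S)-5-hydroxy-7-methoxy-4-oxochroman-2-yl]phenoxy}-5,7-dimethoxy-4-oxochroman-2-yl]phenyl acetate, via mixed trifluoroacetic anhydride 21 (not isolated)
Conditions: (CF3CO)2O, CH2Cl2, 0 °C → rt; aq NaHCO3 work-up
Reagents that add atoms: none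
Why: Intramolecular Friedel–Crafts acylation through the mixed anhydride (6-exo-trig) at a ring A'' carbon activated by two ortho oxygens and one para oxygen, the two candidate positions being identical by symmetry and the C2'' stereocentre not taking part.

Step 14
Reactants: 22 5''-O-methyl 4'''-O-acetyl bis-flavanone
Product: 24 7,7''-di-O-methyltetrahydrohinokiflavone, via 5''-hydroxy 4'''-acetate 23 (not isolated)
Conditions: BCl3 (5 equiv), CH2Cl2, −78 → 0 °C; then MeOH, 0 → 40 °C
Reagents that add atoms: none
Why: Chelation-controlled demethylation, in which BCl3 bound to the C4'' carbonyl cleaves only the peri 5''-O-methyl ether and leaves the 7- and 7''-methoxy groups, after which the methanol quench generates HCl that transesterifies the aryl acetate, so that no base reaches either flavanone stereocentre.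

**Compound list**

1 | 2,6-dimethoxy-1,4-benzoquinone | COC1=CC(=O)C=C(OC)C1=O | starting material
2 | 2,6-dimethoxybenzene-1,4-diol | COc1cc(O)cc(OC)c1O | intermediate
3 | 4-(benzyloxy)-2,6-dimethoxyphenol | COc1cc(OCc2ccccc2)cc(OC)c1O | intermediate
4 | 4-fluorobenzaldehyde | O=Cc1ccc(F)cc1 | starting material
5 | 4-[4-(benzyloxy)-2,6-dimethoxyphenoxy]benzaldehyde | O=Cc1ccc(Oc2c(OC)cc(OCc3ccccc3)cc2OC)cc1 | intermediate
6 | diethyl [2-(methoxy(methyl)amino)-2-oxoethyl]phosphonate | CCOP(=O)(CC(=O)N(C)OC)OCC | starting material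
7 | (E)-3-{4-[4-(benzyloxy)-2,6-dimethoxyphenoxy]phenyl}-N-methoxy-N-methylprop-2-enamide | CON(C)C(=O)/C=C/c1ccc(Oc2c(OC)cc(OCc3ccccc3)cc2OC)cc1 | intermediate
8 | 4-methoxy-6-methyl-2H-pyran-2-one | COC1=CC(=O)OC(C)=C1 | starting material
9 | 6-[(E)-4-{4-[4-(benzyloxy)-2,6-dimethoxyphenoxy]phenyl}-2-oxobut-3-en-1-yl]-4-methoxy-2H-pyran-2-one | COC1=CC(=O)OC(CC(=O)/C=C/c2ccc(Oc3c(OC)cc(OCc4ccccc4)cc3OC)cc2)=C1 | intermediate
10 | methyl (2E,8E)-9-{4-[4-(benzyloxy)-2,6-dimethoxyphenoxy]phenyl}-3-methoxy-5,7-dioxonona-2,8-dienoate (ester carbon and C4 methylene cis) | COC(=O)/C=C(OC)\CC(=O)CC(=O)/C=C/c1ccc(Oc2c(OC)cc(OCc3ccccc3)cc2OC)cc1 | intermediate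
11 | (E)-3-{4-[4-(benzyloxy)-2,6-dimethoxyphenoxy]phenyl}-1-(2,6-dihydroxy-4-methoxyphenyl)prop-2-en-1-one | COc1cc(O)c(c(O)c1)C(=O)/C=C/c1ccc(Oc2c(OC)cc(OCc3ccccc3)cc2OC)cc1 | intermediate
12 | (2S)-2-{4-[4-(benzyloxy)-2,6-dimethoxyphenoxy]phenyl}-5-hydroxy-7-methoxychroman-4-one | COc1cc(O)c2c(c1)O[C@H](c1ccc(Oc3c(OC)cc(OCc4ccccc4)cc3OC)cc1)CC2=O | intermediate
13 | (2S)-5-hydroxy-2-[4-(4-hydroxy-2,6-dimethoxyphenoxy)phenyl]-7-methoxychroman-4-one | COc1cc(O)c2c(c1)O[C@H](c1ccc(Oc3c(OC)cc(O)cc3OC)cc1)CC2=O | intermediate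
14 | 4-acetoxybenzoyl chloride | CC(=O)Oc1ccc(cc1)C(Cl)=O | starting material
15 | Meldrum's acid (2,2-dimethyl-1,3-dioxane-4,6-dione) | CC1(C)OC(=O)CC(=O)O1 | starting material
16 | 5-[(4-acetoxyphenyl)(hydroxy)methylidene]-2,2-dimethyl-1,3-dioxane-4,6-dione | CC(=O)Oc1ccc(cc1)C(O)=C1C(=O)OC(C)(C)OC1=O | intermediate
17 | tert-butyl 3-(4-acetoxyphenyl)-3-oxopropanoate | CC(=O)Oc1ccc(cc1)C(=O)CC(=O)OC(C)(C)C | intermediate
18 | tert-butyl (3R)-3-(4-acetoxyphenyl)-3-hydroxypropanoate | CC(=O)Oc1ccc(cc1)[C@H](O)CC(=O)OC(C)(C)C | intermediate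
19 | tert-butyl (3S)-3-(4-acetoxyphenyl)-3-[4-{4-[(2S)-5-hydroxy-7-methoxy-4-oxochroman-2-yl]phenoxy}-3,5-dimethoxyphenoxy]propanoate | COc1cc(O)c2c(c1)O[C@H](c1ccc(Oc3c(OC)cc(O[C@@H](CC(=O)OC(C)(C)C)c4ccc(OC(C)=O)cc4)cc3OC)cc1)CC2=O | intermediate
20 | (3S)-3-(4-acetoxyphenyl)-3-[4-{4-[(2S)-5-hydroxy-7-methoxy-4-oxochroman-2-yl]phenoxy}-3,5-dimethoxyphenoxy]propanoic acid | COc1cc(O)c2c(c1)O[C@H](c1ccc(Oc3c(OC)cc(O[C@@H](CC(=O)O)c4ccc(OC(C)=O)cc4)cc3OC)cc1)CC2=O | intermediate
21 | mixed anhydride of acid 20 and trifluoroacetic acid | COc1cc(O)c2c(c1)O[C@H](c1ccc(Oc3c(OC)cc(O[C@@H](CC(=O)OC(=O)C(F)(F)F)c4ccc(OC(C)=O)cc4)cc3OC)cc1)CC2=O | intermediate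
22 | 4-[(2S)-6-{4-[(2S)-5-hydroxy-7-methoxy-4-oxochroman-2-yl]phenoxy}-5,7-dimethoxy-4-oxochroman-2-yl]phenyl acetate | COc1cc(O)c2c(c1)O[C@H](c1ccc(Oc3c(OC)cc4c(c3OC)C(=O)C[C@@H](c3ccc(OC(C)=O)cc3)O4)cc1)CC2=O | intermediate
23 | 4-[(2S)-5-hydroxy-6-{4-[(2S)-5-hydroxy-7-methoxy-4-oxochroman-2-yl]phenoxy}-7-methoxy-4-oxochroman-2-yl]phenyl acetate | COc1cc(O)c2c(c1)O[C@H](c1ccc(Oc3c(OC)cc4c(c3O)C(=O)C[C@@H](c3ccc(OC(C)=O)cc3)O4)cc1)CC2=O | intermediate
24 | 7,7''-di-O-methyltetrahydrohinokiflavone, (2S,2''S) | COc1cc(O)c2c(c1)O[C@H](c1ccc(Oc3c(OC)cc4c(c3O)C(=O)C[C@@H](c3ccc(O)cc3)O4)cc1)CC2=O | target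

**Step count**

Total: 14 steps. Longest linear sequence: 12 steps (steps 1–8 and 11–14); the side branch is steps 9–10.

**Steps most likely to fail**

Step 7. The catalyst may discriminate poorly between the two faces of the enone, an uncatalysed closure may run beside the catalysed one, and the amine may reopen the product by retro-Michael reaction and erode the enantiomeric purity. The fallback sets out from chalcone 11 and gives up catalytic face control in favour of a kinetic resolution. Chalcone 11 is closed with NaOAc in refluxing EtOH to racemic 2-{4-[4-(benzyloxy)-2,6-dimethoxyphenoxy]phenyl}-5-hydroxy-7-methoxychroman-4-one F1. F1 is then subjected to asymmetric transfer hydrogenation with RuCl(p-cymene)[(R,R)-TsDPEN] and HCO2H/Et3N in EtOAc at rt, stopped near half conversion. The (2R)-enantiomer should be reduced to (2R,4R)-cis-2-{4-[4-(benzyloxy)-2,6-dimethoxyphenoxy]phenyl}-7-methoxychroman-4,5-diol F2, while the (2S)-ketone is left and is separated by chromatography. The route is rejoined at compound 12, at the cost of at most half of the material.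

Step 6. The opened triketide may close in the aldol mode, relactonise, or add methoxide or its own enol oxygen to the enone, and the chalcone may close to racemic flavanone during work-up. The fallback sets out from aldehyde 5 and builds the chalcone by a Claisen–Schmidt condensation instead of by ring synthesis. Commercial 2',6'-dihydroxy-4'-methoxyacetophenone F3 is protected (NaH, MOMCl, DMF) as 2',6'-bis(methoxymethoxy)-4'-methoxyacetophenone F4. F4 is condensed with 5 (KOH, EtOH/H2O, rt) to the bis(methoxymethyl)-protected chalcone F5. The acetals are removed with HCl in MeOH at rt, kept short to limit cyclisation. The route is rejoined at compound 11.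

Step 5. The dienolate may add in a conjugate sense to the unsaturated amide instead of at the carbonyl, or proton transfer may stall the acylation. The fallback sets out from aldehyde 5 and replaces acylation by aldol addition and oxidation. Wittig homologation with (triphenylphosphoranylidene)acetaldehyde in toluene at 80 °C should give (E)-3-{4-[4-(benzyloxy)-2,6-dimethoxyphenoxy]phenyl}prop-2-enal F6. The lithiated pyranone from 8 (LiN(SiMe3)2, THF, −78 °C) adds 1,2 to F6 to give the racemic allylic alcohol 6-[(E)-4-{4-[4-(benzyloxy)-2,6-dimethoxyphenoxy]phenyl}-2-hydroxybut-3-en-1-yl]-4-methoxy-2H-pyran-2-one F7. F7 is oxidised with MnO2 in CH2Cl2 (or with Dess–Martin periodinane). The route is rejoined at compound 9.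

**Further compounds**

F1 | step 7 | racemic 2-{4-[4-(benzyloxy)-2,6-dimethoxyphenoxy]phenyl}-5-hydroxy-7-methoxychroman-4-one | COc1cc(O)c2c(c1)OC(c1ccc(Oc3c(OC)cc(OCc4ccccc4)cc3OC)cc1)CC2=O
F2 | step 7 | (2R,4R)-cis-2-{4-[4-(benzyloxy)-2,6-dimethoxyphenoxy]phenyl}-7-methoxychroman-4,5-diol | COc1cc(O)c2c(c1)O[C@@H](c1ccc(Oc3c(OC)cc(OCc4ccccc4)cc3OC)cc1)C[C@H]2O
F3 | step 6 | 2',6'-dihydroxy-4'-methoxyacetophenone | COc1cc(O)c(C(C)=O)c(O)c1
F4 | step 6 | 2',6'-bis(methoxymethoxy)-4'-methoxyacetophenone | COCOc1cc(OC)cc(OCOC)c1C(C)=O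
F5 | step 6 | (E)-3-{4-[4-(benzyloxy)-2,6-dimethoxyphenoxy]phenyl}-1-[4-methoxy-2,6-bis(methoxymethoxy)phenyl]prop-2-en-1-one | COCOc1cc(OC)cc(OCOC)c1C(=O)/C=C/c1ccc(Oc2c(OC)cc(OCc3ccccc3)cc2OC)cc1
F6 | step 5 | (E)-3-{4-[4-(benzyloxy)-2,6-dimethoxyphenoxy]phenyl}prop-2-enal | O=C/C=C/c1ccc(Oc2c(OC)cc(OCc3ccccc3)cc2OC)cc1
F7 | step 5 | 6-[(E)-4-{4-[4-(benzyloxy)-2,6-dimethoxyphenoxy]phenyl}-2-hydroxybut-3-en-1-yl]-4-methoxy-2H-pyran-2-one (racemic) | COC1=CC(=O)OC(CC(O)/C=C/c2ccc(Oc3c(OC)cc(OCc4ccccc4)cc3OC)cc2)=C1
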